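Ring B is cut at C7–C8, the bond between the benzylic carbinol carbon of ring A and the methyl-bearing C8: C7 becomes an aryl aldehyde and C8 a 2-iodoalkene. One intramolecular Nozaki–Hiyama–Kishi reaction then forms C7–C8, closes the seven-membered ring B and sets C7, leaving a hydroxyl next to an exocyclic methylene on C8. That hydroxyl afterwards steers hydrogen onto C8, so the C8 methyl ends trans to oxygen and to the C8′ methyl. The precursor is a 4-aryl-4-alkyl-2,6-dimethoxycyclohexadienone (ring C, quaternary C1′): its aryl group (ring A) carries the formyl group ortho to C1′, its alkyl chain carries the (R)-C8′ methyl centre and the iodoalkene.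

Key step: step 13

Atom labels: ring A = arene C1–C6 (C1 bears C7, C2 bears the spiro carbon C1′); ring B = C1, C7, C8, C8′, C7′, C1′, C2; ring C = dienone C1′–C6′ (C4′ is the carbonyl carbon, methoxy groups on C3′ and C5′).
Remark: C1′ carries two identical ring C arms and is not a stereocentre; the target is (7R,8S,8′R) in these labels, and the route controls C8′ (step 4), C7 (step 13) and C8 (step 14).

Step 1
Reactants: 1 4-hydroxy-3,5-dimethoxybenzaldehyde (syringaldehyde)
Product: 2 4-{[tert-butyl(dimethyl)silyl]oxy}-3,5-dimethoxybenzaldehyde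
Conditions: t-BuMe2SiCl, imidazole, DMF, rt
Reagents that add atoms: tert-butyl(chloro)dimethylsilane, CC(C)(C)[Si](C)(C)Cl
Why: O-Silylation (silyl ether protection) masks the phenol, because a free para-hydroxybenzyl bromide would collapse to a quinone methide in step 3, and the aryl silyl ether can later be shed by K2CO3/MeOH without a separate step.

Step 2
Reactants: 2 4-{[tert-butyl(dimethyl)silyl]oxy}-3,5-dimethoxybenzaldehyde
Product: 3 (4-{[tert-butyl(dimethyl)silyl]oxy}-3,5-dimethoxyphenyl)methanol
Conditions: NaBH4, THF/MeOH, 0 °C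
Reagents that add atoms: none
Why: Borohydride reduction of the aryl aldehyde gives the benzylic alcohol and leaves the aryl silyl ether alone at 0 °C.

Step 3
Reactants: 3 (4-{[tert-butyl(dimethyl)silyl]oxy}-3,5-dimethoxyphenyl)methanol
Product: 4 [4-(bromomethyl)-2,6-dimethoxyphenoxy](tert-butyl)dimethylsilane
Conditions: CBr4, PPh3, CH2Cl2, 0 °C
Reagents that add atoms: tetrabromomethane, BrC(Br)(Br)Br
Why: The Appel reaction converts the electron-rich benzylic alcohol into the bromide under neutral conditions that the silyl ether tolerates; the bromide should be used without storage.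

Step 4
Reactants: 5 (4S)-4-benzyl-3-propanoyl-1,3-oxazolidin-2-one; 4 [4-(bromomethyl)-2,6-dimethoxyphenoxy](tert-butyl)dimethylsilane
Product: 7 (4S)-4-benzyl-3-[(2R)-3-(4-{[tert-butyl(dimethyl)silyl]oxy}-3,5-dimethoxyphenyl)-2-methylpropanoyl]-1,3-oxazolidin-2-one, via sodium Z-enolate 6 (not isolated)
Conditions: NaN(SiMe3)2, THF, −78 °C; then 4, −78 → −30 °C
Reagents that add atoms: none
Why: Evans asymmetric alkylation: the chelated sodium Z-enolate 6 should be attacked by the reactive benzylic bromide on the face opposite the C4 benzyl group of the auxiliary, which sets the (R) methyl-bearing centre that becomes C8′.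

Step 5
Reactants: 7 (4S)-4-benzyl-3-[(2R)-3-(4-{[tert-butyl(dimethyl)silyl]oxy}-3,5-dimethoxyphenyl)-2-methylpropanoyl]-1,3-oxazolidin-2-one
Product: 8 (2R)-3-(4-{[tert-butyl(dimethyl)silyl]oxy}-3,5-dimethoxyphenyl)-2-methylpropan-1-ol
Conditions: LiBH4, H2O (1 equiv), Et2O, 0 °C
Reagents that add atoms: none
Why: Reductive cleavage of the N-acyloxazolidinone with LiBH4 gives the primary alcohol and releases the auxiliary without epimerising the α-centre.

Step 6
Reactants: 8 (2R)-3-(4-{[tert-butyl(dimethyl)silyl]oxy}-3,5-dimethoxyphenyl)-2-methylpropan-1-ol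
Product: 9 (2R)-3-(4-{[tert-butyl(dimethyl)silyl]oxy}-3,5-dimethoxyphenyl)-2-methylpropanal
Conditions: Dess–Martin periodinane, CH2Cl2, 0 °C → rt
Reagents that add atoms: none
Why: Dess–Martin oxidation gives the α-branched aldehyde under neutral conditions that do not enolise the new stereocentre; 9 should be used at once.

Step 7
Reactants: 9 (2R)-3-(4-{[tert-butyl(dimethyl)silyl]oxy}-3,5-dimethoxyphenyl)-2-methylpropanal
Product: 11 2,6-dimethoxy-4-[(2R)-2-methylbut-3-yn-1-yl]phenol, via silylated alkyne 10 (not isolated)
Conditions: dimethyl (1-diazo-2-oxopropyl)phosphonate, K2CO3, MeOH, 0 °C → rt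
Reagents that add atoms: dimethyl (1-diazo-2-oxopropyl)phosphonate, CC(=O)C(=[N+]=[N-])P(=O)(OC)OC
Why: Seyferth–Gilbert homologation with the Ohira–Bestmann reagent should turn the aldehyde into the terminal alkyne at 0 °C, where enolisation of the α-branched aldehyde is slow, and the same K2CO3/MeOH methanolyses the base-labile aryl silyl ether of 10 to free the phenol (the order of the two events does not change the outcome).

Step 8
Reactants: 11 2,6-dimethoxy-4-[(2R)-2-methylbut-3-yn-1-yl]phenol
Product: 12 4-[(2R)-3-iodo-2-methylbut-3-en-1-yl]-2,6-dimethoxyphenol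
Conditions: NaI, Me3SiCl, H2O, MeCN, 0 °C → rt
Reagents that add atoms: sodium iodide, [Na+].[I-]
Why: Markovnikov hydroiodination of the terminal alkyne by HI made in the flask puts iodine on the internal carbon (the future C8) and gives the 2-iodo-1-alkene without involving the stereocentre or the aryl methyl ethers.

Step 9
Reactants: 13 (3,4,5-trimethoxyphenyl)methanol
Product: 14 tert-butyl(dimethyl)[(3,4,5-trimethoxybenzyl)oxy]silane
Conditions: t-BuMe2SiCl, imidazole, DMF, rt
Reagents that add atoms: tert-butyl(chloro)dimethylsilane, CC(C)(C)[Si](C)(C)Cl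
Why: Silyl ether protection keeps the benzylic hydroxyl from acting as an oxygen nucleophile in step 10, so that only the two equivalent free ring positions (the future C2) can react.

Step 10
Reactants: 12 4-[(2R)-3-iodo-2-methylbut-3-en-1-yl]-2,6-dimethoxyphenol; 14 tert-butyl(dimethyl)[(3,4,5-trimethoxybenzyl)oxy]silane
Product: 16 4-[6-({[tert-butyl(dimethyl)silyl]oxy}methyl)-2,3,4-trimethoxyphenyl]-4-[(2R)-3-iodo-2-methylbut-3-en-1-yl]-2,6-dimethoxycyclohexa-2,5-dien-1-one, via aryloxy-λ3-iodane 15 (not isolated)
Conditions: PhI(OAc)2, 14 in excess, (CF3)2CHOH, −20 → 0 °C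
Reagents that add atoms: none
Why: Proposed new method: the phenol exchanges an acetate on trivalent iodine to give 15, loss of iodobenzene and acetate in the ionising, non-nucleophilic fluoroalcohol makes ring C an electrophile, and its para carbon (future C1′) should then be attacked by the free ring position of 14 next to CH2OSi (activated by one ortho and one para methoxy group), proton loss restoring ring A and leaving the 4-aryl-4-alkyl dienone; the closest known reaction types are the intramolecular phenol–arene spirocyclisation with trivalent iodine reagents and the intermolecular para-allylation of 4-alkylphenols with allylsilanes under the same conditions, and 14 is used in excess at low temperature to outrun loss of a C7′ proton.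

Step 11
Reactants: 16 4-[6-({[tert-butyl(dimethyl)silyl]oxy}methyl)-2,3,4-trimethoxyphenyl]-4-[(2R)-3-iodo-2-methylbut-3-en-1-yl]-2,6-dimethoxycyclohexa-2,5-dien-1-one
Product: 17 4-[6-(hydroxymethyl)-2,3,4-trimethoxyphenyl]-4-[(2R)-3-iodo-2-methylbut-3-en-1-yl]-2,6-dimethoxycyclohexa-2,5-dien-1-one
Conditions: Bu4NF, AcOH, THF, 0 °C
Reagents that add atoms: none
Why: Fluoride-mediated desilylation, buffered with acetic acid so that neither the dienone nor the alkenyl iodide meets free base, should release the benzylic alcohol.

Step 12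
Reactants: 17 4-[6-(hydroxymethyl)-2,3,4-trimethoxyphenyl]-4-[(2R)-3-iodo-2-methylbut-3-en-1-yl]-2,6-dimethoxycyclohexa-2,5-dien-1-one
Product: 18 2-{1-[(2R)-3-iodo-2-methylbut-3-en-1-yl]-3,5-dimethoxy-4-oxocyclohexa-2,5-dien-1-yl}-3,4,5-trimethoxybenzaldehyde
Conditions: MnO2, CH2Cl2, rt
Reagents that add atoms: none
Why: MnO2 oxidation is selective for the electron-rich benzylic alcohol and is neutral, so the dienone, the alkenyl iodide and the C8′ centre should stay untouched.

Step 13
Reactants: 18 2-{1-[(2R)-3-iodo-2-methylbut-3-en-1-yl]-3,5-dimethoxy-4-oxocyclohexa-2,5-dien-1-yl}-3,4,5-trimethoxybenzaldehyde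
Product: 20 (7R,8′R)-spirodienone allylic alcohol (ring B closed; exocyclic methylene on C8; C7 hydroxyl cis to the C8′ methyl), via alkenyl–CrCl2 species 19 (not isolated)
Conditions: CrCl2 (excess), NiCl2 (cat.), degassed DMSO, rt, 0.005 M
Reagents that add atoms: none
Why: CrCl2 reduces NiCl2 to zerovalent nickel, which undergoes oxidative addition to the C8–I bond, and transmetalation to trivalent chromium gives 19, whose C8–Cr bond adds to the C7 aldehyde through a closed, oxygen-bound transition state. The closest known reaction type is the intramolecular Nozaki–Hiyama–Kishi closure of medium and large rings from 2-iodo-1-alkenes and aldehydes. Ring B closes in the 7-exo-trig mode, the carbonyl oxygen staying outside the new ring, and only three freely rotating bonds (C1′–C7′, C7′–C8′, C8′–C8) lie between the reacting carbons. The new C7 centre is controlled by the C8′ stereocentre: allylic strain holds H8′ near the plane of the C8 alkene, and with the C8′ methyl and the chromium-bound oxygen both pseudo-equatorial in the chair-like seven-membered transition state the hydroxyl should end cis to that methyl (7R). The step needs aldehyde-over-dienone chemoselectivity and this facial selectivity: the C–Cr bond is a selective nucleophile for aldehydes and leaves ketone and enone carbonyl groups alone, the β-carbons of ring C are shielded by the quaternary C1′, the medium is neutral so ring C cannot rearrange, and the nickel loading is kept low to suppress nickel-mediated conjugate addition.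

Step 14
Reactants: 20 (7R,8′R)-spirodienone allylic alcohol
Product: 21 (7R,8S,8′R)-spirodienone alcohol (C8 methyl trans to the C7 hydroxyl and trans to the C8′ methyl)
Conditions: [Ir(cod)(PCy3)(py)]PF6 (cat.), H2 (1 atm), CH2Cl2, 0 °C
Reagents that add atoms: none
Why: Hydroxyl-directed homogeneous hydrogenation: the C7 hydroxyl binds the cationic iridium centre, so hydrogen should add to the exocyclic alkene from the oxygen face, the new C8–H is cis to C7–O and the C8 methyl ends trans to oxygen and trans to the C8′ methyl (8S), while the conjugated, trisubstituted alkenes of ring C are much slower at low loading and 1 atm.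

Step 15
Reactants: 21 (7R,8S,8′R)-spirodienone alcohol
Product: 22 target CNP0201356.1, the C7 benzoate of 21
Conditions: PhCOCl, pyridine, DMAP (cat.), CH2Cl2, 0 °C → rt
Reagents that add atoms: benzoyl chloride, O=C(Cl)c1ccccc1
Why: DMAP-catalysed O-acylation (esterification with an acid chloride) proceeds with retention at C7 and without acid, which protects ring C from rearrangement.

Compound list
1 | 4-hydroxy-3,5-dimethoxybenzaldehyde (syringaldehyde) | COc1cc(C=O)cc(OC)c1O | starting material
2 | 4-{[tert-butyl(dimethyl)silyl]oxy}-3,5-dimethoxybenzaldehyde | COc1cc(C=O)cc(OC)c1O[Si](C)(C)C(C)(C)C | intermediate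
3 | (4-{[tert-butyl(dimethyl)silyl]oxy}-3,5-dimethoxyphenyl)methanol | COc1cc(CO)cc(OC)c1O[Si](C)(C)C(C)(C)C | intermediate
4 | [4-(bromomethyl)-2,6-dimethoxyphenoxy](tert-butyl)dimethylsilane | COc1cc(CBr)cc(OC)c1O[Si](C)(C)C(C)(C)C | intermediate
5 | (4S)-4-benzyl-3-propanoyl-1,3-oxazolidin-2-one | CCC(=O)N1[C@@H](Cc2ccccc2)COC1=O | starting material
6 | sodium (Z)-enolate of 5 (formed in the flask) | C/C=C(\[O-])N1[C@@H](Cc2ccccc2)COC1=O.[Na+] | intermediate
7 | (4S)-4-benzyl-3-[(2R)-3-(4-{[tert-butyl(dimethyl)silyl]oxy}-3,5-dimethoxyphenyl)-2-methylpropanoyl]-1,3-oxazolidin-2-one | COc1cc(C[C@@H](C)C(=O)N2[C@@H](Cc3ccccc3)COC2=O)cc(OC)c1O[Si](C)(C)C(C)(C)C | intermediate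
8 | (2R)-3-(4-{[tert-butyl(dimethyl)silyl]oxy}-3,5-dimethoxyphenyl)-2-methylpropan-1-ol | COc1cc(C[C@@H](C)CO)cc(OC)c1O[Si](C)(C)C(C)(C)C | intermediate
9 | (2R)-3-(4-{[tert-butyl(dimethyl)silyl]oxy}-3,5-dimethoxyphenyl)-2-methylpropanal | COc1cc(C[C@@H](C)C=O)cc(OC)c1O[Si](C)(C)C(C)(C)C | intermediate
10 | tert-butyl{2,6-dimethoxy-4-[(2R)-2-methylbut-3-yn-1-yl]phenoxy}dimethylsilane (formed in the flask) | COc1cc(C[C@@H](C)C#C)cc(OC)c1O[Si](C)(C)C(C)(C)C | intermediate
11 | 2,6-dimethoxy-4-[(2R)-2-methylbut-3-yn-1-yl]phenol | COc1cc(C[C@@H](C)C#C)cc(OC)c1O | intermediate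
12 | 4-[(2R)-3-iodo-2-methylbut-3-en-1-yl]-2,6-dimethoxyphenol | COc1cc(C[C@@H](C)C(I)=C)cc(OC)c1O | intermediate
13 | (3,4,5-trimethoxyphenyl)methanol | COc1cc(CO)cc(OC)c1OC | starting material
14 | tert-butyl(dimethyl)[(3,4,5-trimethoxybenzyl)oxy]silane | COc1cc(CO[Si](C)(C)C(C)(C)C)cc(OC)c1OC | intermediate
15 | acetoxy{4-[(2R)-3-iodo-2-methylbut-3-en-1-yl]-2,6-dimethoxyphenoxy}(phenyl)-λ3-iodane (formed in the flask) | COc1cc(C[C@@H](C)C(I)=C)cc(OC)c1OI(OC(C)=O)c1ccccc1 | intermediate
16 | 4-[6-({[tert-butyl(dimethyl)silyl]oxy}methyl)-2,3,4-trimethoxyphenyl]-4-[(2R)-3-iodo-2-methylbut-3-en-1-yl]-2,6-dimethoxycyclohexa-2,5-dien-1-one | COC1=CC(C[C@@H](C)C(I)=C)(C=C(OC)C1=O)c1c(CO[Si](C)(C)C(C)(C)C)cc(OC)c(OC)c1OC | intermediate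
17 | 4-[6-(hydroxymethyl)-2,3,4-trimethoxyphenyl]-4-[(2R)-3-iodo-2-methylbut-3-en-1-yl]-2,6-dimethoxycyclohexa-2,5-dien-1-one | COC1=CC(C[C@@H](C)C(I)=C)(C=C(OC)C1=O)c1c(CO)cc(OC)c(OC)c1OC | intermediate
18 | 2-{1-[(2R)-3-iodo-2-methylbut-3-en-1-yl]-3,5-dimethoxy-4-oxocyclohexa-2,5-dien-1-yl}-3,4,5-trimethoxybenzaldehyde (precursor of the key step) | COC1=CC(C[C@@H](C)C(I)=C)(C=C(OC)C1=O)c1c(C=O)cc(OC)c(OC)c1OC | intermediate
19 | alkenyl–CrCl2 species from 18, chromium on C8 (formed in the flask) | COC1=CC(C[C@@H](C)C(=C)[Cr](Cl)Cl)(C=C(OC)C1=O)c1c(C=O)cc(OC)c(OC)c1OC | intermediate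
20 | (7R,8′R)-spirodienone allylic alcohol: ring B closed, exocyclic methylene on C8, C7 hydroxyl cis to the C8′ methyl (product of the key step) | COC1=CC2(C=C(OC)C1=O)C[C@@H](C)C(=C)[C@@H](O)c1cc(OC)c(OC)c(OC)c12 | intermediate
21 | (7R,8S,8′R)-spirodienone alcohol: C8 methyl trans to the C7 hydroxyl and to the C8′ methyl | COC1=CC2(C=C(OC)C1=O)C[C@@H](C)[C@H](C)[C@@H](O)c1cc(OC)c(OC)c(OC)c12 | intermediate
22 | CNP0201356.1, the (7R,8S,8′R) C7 benzoate | COC1=CC2(C=C(OC)C1=O)C[C@@H](C)[C@H](C)[C@@H](OC(=O)c1ccccc1)c1cc(OC)c(OC)c(OC)c12 | target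

Total step count: 15. Longest linear sequence: 14 steps (steps 1–8 and 10–15; step 9 is the one-step branch to 14).

Steps most likely to fail

Step 10 (the one step that lacks direct precedent). What may go wrong: after oxidation ring C may lose a benzylic proton from C7′ (quinone methide formation, then arene capture at C7′), the arene may attack a methoxy-bearing ortho carbon instead of the para carbon, or the acid set free may trigger aryl migration in the product (dienone–phenol rearrangement). The fallback uses known reaction types and makes the C2–C1′ bond intramolecularly through a temporary silicon tether; it sets out from alkyne 11 and alcohol 13 and returns at alcohol 17. Alcohol 13 is silylated with Me2SiHCl/Et3N to the hydrosilane [(3,4,5-trimethoxybenzyl)oxy]dimethylsilane F1. F1 is added to the terminal alkyne of 11 with [Cp*Ru(MeCN)3]PF6 (Markovnikov hydrosilylation) to give the C8-silyl vinylsilane phenol F2. PhI(OAc)2 in (CF3)2CHOH at high dilution then effects the intramolecular phenol–arene spirocyclisation, in which the tether can deliver the arene only to the para carbon, and gives the silicon-bridged spirodienone F3. N-Iodosuccinimide in MeCN exchanges silicon on C8 for iodine with the alkene staying in place (iododesilylation), and Bu4NF removes the remaining silyl group from the C7 oxygen, which gives 17.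

Step 13 (key step). What may go wrong: poor facial selectivity at C7, because the two faces of the aldehyde differ only through the C8′ methyl two atoms away, or nickel-mediated conjugate addition of the alkenyl group to ring C. The fallback moves control of C7 from the C–C bond formation to a catalyst-controlled ketone reduction; it sets out from 18 and returns at 20. The closure is run on 18 as in step 13 without regard to the C7 outcome, and the mixture of 20 and the C7 epimer of 20 F4 is oxidised with MnO2 to the single ring B enone F5 (C7 ketone conjugated to ring A and to the C8 methylene). F5 is reduced with 2-methyl-CBS-oxazaborolidine (the enantiomer chosen for the required face) and catecholborane at −78 °C (Corey–Bakshi–Shibata reduction). This should give the 7R alcohol 20, in the same sense as the substrate bias (hydride anti to the C8′ methyl). The ring C carbonyl, flanked in its plane by two methoxy groups, should bind the oxazaborolidine boron far less readily and stay untouched.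

Step 7. What may go wrong: base-induced enolisation of the α-branched aldehyde 9 before it is homologated, which would erode the stereocentre on which C7 and C8 later depend, or incomplete methanolysis of the aryl silyl ether. The fallback is a base-free dibromo-olefination followed by carbenoid rearrangement; it sets out from 9 and returns at 11. Aldehyde 9 is treated with CBr4/PPh3 (first stage of the Corey–Fuchs sequence) to give the 1,1-dibromoalkene F6. n-BuLi in THF at −78 °C (bromine–lithium exchange, Fritsch–Buttenberg–Wiechell rearrangement, protonation on work-up) gives the silylated alkyne 10, now isolated, and Bu4NF then frees the phenol to give 11.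

Further compounds
F1 | step 10 | hydrosilane [(3,4,5-trimethoxybenzyl)oxy]dimethylsilane | COc1cc(CO[SiH](C)C)cc(OC)c1OC
F2 | step 10 | C8-silyl vinylsilane phenol, 4-[(2R)-3-{dimethyl[(3,4,5-trimethoxybenzyl)oxy]silyl}-2-methylbut-3-en-1-yl]-2,6-dimethoxyphenol | COc1cc(C[C@@H](C)C(=C)[Si](C)(C)OCc2cc(OC)c(OC)c(OC)c2)cc(OC)c1O
F3 | step 10 | silicon-bridged spirodienone (C8–SiMe2–O–C7 bridge, C2–C1′ bond formed) | COC1=CC2(C=C(OC)C1=O)C[C@@H](C)C(=C)[Si](C)(C)OCc1cc(OC)c(OC)c(OC)c12
F4 | step 13 | C7 epimer of 20, (7S,8′R) | COC1=CC2(C=C(OC)C1=O)C[C@@H](C)C(=C)[C@H](O)c1cc(OC)c(OC)c(OC)c12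
F5 | step 13 | ring B enone (C7 ketone, C8 methylene, 8′R) | COC1=CC2(C=C(OC)C1=O)C[C@@H](C)C(=C)C(=O)c1cc(OC)c(OC)c(OC)c12
F6 | step 7 | 1,1-dibromoalkene, tert-butyl{4-[(2R)-4,4-dibromo-2-methylbut-3-en-1-yl]-2,6-dimethoxyphenoxy}dimethylsilane | COc1cc(C[C@@H](C)C=C(Br)Br)cc(OC)c1O[Si](C)(C)C(C)(C)C
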